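The route rests on opening the ten-membered carbocycle at C9–C10: in the target C10 carries a methyl group next to the hemiketal carbon C1, so this bond can be made as the trisubstituted alkene of an α-methyl enone. Ring-closing metathesis of a C1 isopropenyl ketone with the C8 vinyl group forms the bond and the ring in one operation. The precursor is a seco diene whose butenolide (C6, C7, C11, C12 and the ring oxygen) already bears the C5–C6 enol-lactone alkene with C4 cis to C7; a diisopropylsilylene bridge from O4 to O8 enforces that geometry and holds both reacting chains on one face.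

Key step: step 15

Remarks on the chemistry (assumptions, one line each)
- Numbering is germacrane numbering: C1 hemiketal carbon, C4 ether carbon with its methyl, C5=C6 enol-lactone alkene, C7=C11 butenolide alkene, C8 ester-bearing carbon, C10 methyl-bearing carbon, C12 lactone carbonyl, C13 acetoxymethyl carbon.
- Structural check: 4R, 8S and the 5E enol-lactone alkene (C4 trans to the ring oxygen) are common to the seco diene, the ring-closed enone and the target; the new C9–C10 alkene is Z (ring-cis).
- In an open chain the 5E alkene is the more crowded isomer, so O4 and O8 are carried as one cyclic diisopropylsilylene and the alkene is generated inside the eight-membered siloxane ring, where only this geometry can form; one fluoride treatment removes the bridge.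
- The C1 ketone is unmasked from an alkyne after all organolithium chemistry, and no alkene has to be cleaved anywhere in the route.
- Assumption: the natural C10 configuration (methyl on the side of the one-atom oxygen bridge) is the thermodynamically preferred epimer of the bridged hemiketal.
- The glycidyl tosylate is R although it comes from the S epoxy alcohol without any change at carbon, because the sulfonate raises the CIP rank of its CH2 group.

Step 1
Reactants: 1 diethyl furan-3,4-dicarboxylate
Product: 2 furan-3,4-diyldimethanol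
Conditions: LiAlH4, THF, 0 °C → rt
Reagents that add atoms: none
Why: Ester reduction with LiAlH4 leaves the furan untouched and gives the symmetrical diol whose two arms become C8 and C13.

Step 2
Reactants: 2 furan-3,4-diyldimethanol
Product: 3 [4-({[tert-butyl(dimethyl)silyl]oxy}methyl)furan-3-yl]methanol
Conditions: NaH (1.0 equiv), THF, rt; TBSCl (1.0 equiv)
Reagents that add atoms: tert-butyldimethylsilyl chloride, CC(C)(C)[Si](C)(C)Cl
Why: Monosilylation of the symmetrical diol through its monosodium alkoxide (Williamson-type O-silylation) desymmetrises the two arms, and the bulky non-coordinating silyl ether later keeps the C13 arm from directing lithiation.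

Step 3
Reactants: 3 [4-({[tert-butyl(dimethyl)silyl]oxy}methyl)furan-3-yl]methanol
Product: 4 4-({[tert-butyl(dimethyl)silyl]oxy}methyl)furan-3-carbaldehyde
Conditions: MnO2, CH2Cl2, rt
Reagents that add atoms: none
Why: Activated MnO2 oxidises the furylic (benzylic-type) primary alcohol to the aldehyde without over-oxidation or loss of the silyl ether.

Step 4
Reactants: 4 4-({[tert-butyl(dimethyl)silyl]oxy}methyl)furan-3-carbaldehyde; 5 vinylmagnesium bromide
Product: 6 rac-1-[4-({[tert-butyl(dimethyl)silyl]oxy}methyl)furan-3-yl]prop-2-en-1-ol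
Conditions: THF, −78 °C → 0 °C; then H2O
Reagents that add atoms: none
Why: Grignard 1,2-addition to the aromatic aldehyde installs C9 and the C8 carbinol as a racemate that is resolved in the next step.

Step 5
Reactants: 6 rac-1-[4-({[tert-butyl(dimethyl)silyl]oxy}methyl)furan-3-yl]prop-2-en-1-ol
Product: 7 (S)-1-[4-({[tert-butyl(dimethyl)silyl]oxy}methyl)furan-3-yl]prop-2-en-1-ol
Conditions: immobilised Candida antarctica lipase B, vinyl acetate, MTBE, 30 °C, to just beyond half conversion
Reagents that add atoms: none
Why: Lipase-catalysed kinetic resolution by transesterification acylates the R alcohol (aryl as large, vinyl as medium substituent) much faster, so the recovered alcohol should be the S enantiomer, which is the C8 configuration of the target.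

Step 6
Reactants: 8 2-methylprop-2-en-1-ol
Product: 10 (R)-(2-methyloxiran-2-yl)methyl 4-methylbenzenesulfonate, via (S)-2-methylglycidol 9 (not isolated)
Conditions: Ti(OiPr)4 (5 mol%), L-(+)-diisopropyl tartrate (6 mol%), cumene hydroperoxide, 4 Å molecular sieves, CH2Cl2, −20 °C; then TsCl, Et3N, DMAP (cat.), −10 °C
Reagents that add atoms: cumene hydroperoxide, CC(C)(OO)c1ccccc1; 4-toluenesulfonyl chloride, Cc1ccc(cc1)S(Cl)(=O)=O
Why: Sharpless asymmetric epoxidation with the L-(+)-tartrate ligand sets the quaternary centre that becomes C4 (S epoxy alcohol), and tosylation in the same pot avoids isolating the water-soluble epoxy alcohol.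

Step 7
Reactants: 10 (R)-(2-methyloxiran-2-yl)methyl 4-methylbenzenesulfonate; 11 2-methylbut-1-en-3-yne
Product: 14 (R)-2-methyl-2-(4-methylpent-4-en-2-yn-1-yl)oxirane, via lithium 3-methylbut-3-en-1-ynide 12 (not isolated), via ring-opened hydroxy tosylate 13 (not isolated)
Conditions: n-BuLi, THF, −78 °C; BF3·OEt2, then 10, −78 °C; H2O; K2CO3, MeOH, rt
Reagents that add atoms: none
Why: BF3-promoted acetylide opening occurs at the unsubstituted epoxide carbon (the neopentyl sulfonate resists direct displacement) and base then closes the tertiary alkoxide onto the tosylate (intramolecular Williamson epoxide formation), so no bond to the stereocentre is broken and its configuration is kept.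

Step 8
Reactants: 7 (S)-1-[4-({[tert-butyl(dimethyl)silyl]oxy}methyl)furan-3-yl]prop-2-en-1-ol; 14 (R)-2-methyl-2-(4-methylpent-4-en-2-yn-1-yl)oxirane
Product: 16 (S)-1-{4-({[tert-butyl(dimethyl)silyl]oxy}methyl)-2-[(R)-2-hydroxy-2,6-dimethylhept-6-en-4-yn-1-yl]furan-3-yl}prop-2-en-1-ol, via dilithiated furan carbinol 15 (not isolated)
Conditions: n-BuLi (2.1 equiv), THF, −78 °C → 0 °C; then 14, BF3·OEt2, −78 °C; H2O
Reagents that add atoms: none
Why: The lithium alkoxide directs the second lithiation to the adjacent furan α-carbon (directed ortho-metalation) and the furyllithium opens the 2,2-disubstituted epoxide at its CH2 under BF3 activation, which forms the C5–C6 bond and frees the C4 tertiary alcohol with the epoxide configuration intact.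

Step 9
Reactants: 16 (S)-1-{4-({[tert-butyl(dimethyl)silyl]oxy}methyl)-2-[(R)-2-hydroxy-2,6-dimethylhept-6-en-4-yn-1-yl]furan-3-yl}prop-2-en-1-ol
Product: 17 (S)-1-{4-(hydroxymethyl)-2-[(R)-2-hydroxy-2,6-dimethylhept-6-en-4-yn-1-yl]furan-3-yl}prop-2-en-1-ol
Conditions: TBAF, AcOH, THF, 0 °C
Reagents that add atoms: none
Why: Fluoride-induced desilylation buffered with acetic acid removes the primary silyl ether while sparing the sensitive furyl vinyl carbinol.

Step 10
Reactants: 17 (S)-1-{4-(hydroxymethyl)-2-[(R)-2-hydroxy-2,6-dimethylhept-6-en-4-yn-1-yl]furan-3-yl}prop-2-en-1-ol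
Product: 18 {5-[(R)-2-hydroxy-2,6-dimethylhept-6-en-4-yn-1-yl]-4-[(S)-1-hydroxyprop-2-en-1-yl]furan-3-yl}methyl acetate
Conditions: AcCl (1.05 equiv), 2,4,6-collidine, CH2Cl2, −78 °C
Reagents that add atoms: acetyl chloride, CC(Cl)=O
Why: Chemoselective acetylation with acetyl chloride and a hindered base at low temperature is confined to the unhindered primary hydroxyl and installs the C13 acetate, leaving the secondary C8 and tertiary C4 hydroxyls free.

Step 11
Reactants: 18 {5-[(R)-2-hydroxy-2,6-dimethylhept-6-en-4-yn-1-yl]-4-[(S)-1-hydroxyprop-2-en-1-yl]furan-3-yl}methyl acetate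
Product: 20 {5-[(R)-2-hydroxy-2,6-dimethyl-5-oxohept-6-en-1-yl]-4-[(S)-1-hydroxyprop-2-en-1-yl]furan-3-yl}methyl acetate (in equilibrium with its cyclic hemiketal), via cyclic enol ether 19 (not isolated)
Conditions: PdCl2(MeCN)2 (5 mol%), MeCN–H2O, rt
Reagents that add atoms: water, O
Why: Divalent palladium activates the alkyne for 5-endo-dig attack by the homopropargylic C4 hydroxyl (alkynol cycloisomerisation), which places the oxygen at C1, and hydrolysis of the cyclic enol ether by the water present unmasks the isopropenyl ketone regiospecifically.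

Step 12
Reactants: 20 {5-[(R)-2-hydroxy-2,6-dimethyl-5-oxohept-6-en-1-yl]-4-[(S)-1-hydroxyprop-2-en-1-yl]furan-3-yl}methyl acetate
Product: 21 (4R,8S)-silylene-bridged furan (O4 and O8 of 20 joined by Si(iPr)2 in an eight-membered 1,3-dioxa-2-silacycle fused to the furan)
Conditions: iPr2Si(OTf)2, 2,6-lutidine, CH2Cl2 (high dilution), −78 °C → 0 °C
Reagents that add atoms: diisopropylsilyl bis(trifluoromethanesulfonate), CC(C)[Si](OS(=O)(=O)C(F)(F)F)(OS(=O)(=O)C(F)(F)F)C(C)C
Why: Silylene acetal formation should start at the secondary C8 hydroxyl and finish by intramolecular capture of the remaining silyl triflate by the C4 hydroxyl of the open hydroxy-ketone tautomer, the adjacent arms on the furan favouring closure of the eight-membered ring.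

Step 13
Reactants: 21 (4R,8S)-silylene-bridged furan
Product: 23 (4R,8S)-silylene-bridged γ-hydroxybutenolide (carbonyl at C12 and hemiketal hydroxyl at C6; both C6 epimers), via furan endoperoxide 22 (not isolated)
Conditions: O2, hν, tetraphenylporphyrin (cat.), CH2Cl2, −78 °C; then iPr2NEt, −78 °C → rt
Reagents that add atoms: dioxygen, O=O
Why: Singlet oxygen adds across the electron-rich furan in a [4+2] cycloaddition and the amine removes the only bridgehead hydrogen of the endoperoxide, at C12 (Kornblum–DeLaMare rearrangement), so the carbonyl appears at C12 while the electron-poor and monosubstituted alkenes stay inert.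

Step 14
Reactants: 23 (4R,8S)-silylene-bridged γ-hydroxybutenolide
Product: 25 (4R,5E,8S)-silylene-bridged seco diene (γ-alkylidene butenolide with C1 isopropenyl ketone and C8 vinyl group), via pseudo-acid mesylate 24 (not isolated)
Conditions: MsCl, Et3N, CH2Cl2, −20 °C → 0 °C
Reagents that add atoms: none
Why: Mesylation of the pseudo-acid hydroxyl and β-elimination of methanesulfonic acid with a C5 hydrogen gives the alkylidene butenolide, and because the new C5–C6 double bond lies inside the eight-membered siloxane ring it can only form with C4 cis to C7.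

Step 15
Reactants: 25 (4R,5E,8S)-silylene-bridged seco diene
Product: 26 (4R,5E,8S,9Z)-13-acetoxy-1-oxogermacra-5,7(11),9-trien-12,6-olide O4,O8-diisopropylsilylene (ten-membered enone)
Conditions: second-generation Grubbs catalyst RuCl2(H2IMes)(PCy3)(=CHPh) (10–20 mol%), toluene (1 mM), 80 °C, argon sparge
Reagents that add atoms: none
Why: Metathesis begins by exchange of the benzylidene ligand with the terminal C8 vinyl group; the new ruthenium carbene then adds across the 1,1-disubstituted alkene of the C1 ketone to give a ruthenacyclobutane, whose fragmentation expels ethene and leaves the C9–C10 double bond. The closest known reaction type is ring-closing metathesis of a vinyl carbinol derivative with an α-methyl vinyl ketone to give medium-ring and macrocyclic 2-methylcycloalkenones. The ten-membered carbocycle is closed by joining the two alkene termini of a chain whose C5–C6–C7 segment is already held cis by the enol lactone, and the siloxane ring that spans C4 and C8 places the C3 chain and the C9 vinyl on the same face. No stereocentre is formed, and the ten-membered ring can hold only the Z (ring-cis) enone. Site selectivity among four alkenes is needed and is secured because the enol-lactone alkene is trisubstituted and conjugated, the butenolide alkene is tetrasubstituted, and the enone alkene is too electron-poor to initiate, so the catalyst loads only at C8. High dilution and removal of ethene should hold back intermolecular metathesis.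

Step 16
Reactants: 26 (4R,5E,8S,9Z)-ten-membered enone
Product: 27 (4R,5E,8S)-13-acetoxy-1-oxogermacra-5,7(11)-dien-12,6-olide O4,O8-diisopropylsilylene (C10 epimers)
Conditions: [(Ph3P)CuH]6, benzene, degassed H2O, rt
Reagents that add atoms: none
Why: Conjugate reduction by the copper hydride delivers hydride to the enone β-carbon C9 in preference to the tetrasubstituted butenolide and the hindered enol-lactone diene, and protonation of the enolate by water gives the ketone as C10 epimers that are converged in the next step.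

Step 17
Reactants: 27 (4R,5E,8S)-saturated ketone (C10 epimers)
Product: 29 (1S,4R,5E,8S,10R)-13-acetoxy-1,8-dihydroxy-1,4-epoxygermacra-5,7(11)-dien-12,6-olide, via desilylated keto diol 28 (not isolated)
Conditions: HF·pyridine, pyridine, THF, 0 °C → rt; then pyridinium p-toluenesulfonate (cat.), CH2Cl2, rt
Reagents that add atoms: none
Why: Fluoride-induced desilylation frees the C4 hydroxyl, which adds across the ring to the C1 ketone to give the cis-bridged five-membered hemiketal (the only unstrained mode of bridging, which fixes C1), and acid-catalysed equilibration through the open keto form and its enol should converge C10 on the epimer with the methyl on the oxygen-bridge side.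

Step 18
Reactants: 30 2-{[tert-butyl(dimethyl)silyl]oxy}acetaldehyde; 31 ethyl 2-(triphenylphosphoranylidene)propanoate
Product: 32 ethyl (E)-4-{[tert-butyl(dimethyl)silyl]oxy}-2-methylbut-2-enoate
Conditions: CH2Cl2, rt
Reagents that add atoms: none
Why: Wittig olefination with the α-methyl stabilised ylide should give the trisubstituted E enoate, as is usual for stabilised ylides and aldehydes.

Step 19
Reactants: 32 ethyl (E)-4-{[tert-butyl(dimethyl)silyl]oxy}-2-methylbut-2-enoate
Product: 33 (E)-4-{[tert-butyl(dimethyl)silyl]oxy}-2-methylbut-2-enoic acid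
Conditions: LiOH, THF–H2O, 0 °C; then aq HCl to pH 4
Reagents that add atoms: lithium hydroxide, [Li+].[OH-]
Why: Saponification of the ethyl ester at low temperature liberates the acid while the primary silyl ether and the alkene geometry are retained.

Step 20
Reactants: 29 (1S,4R,5E,8S,10R)-13-acetoxy-1,8-dihydroxy-1,4-epoxygermacra-5,7(11)-dien-12,6-olide; 33 (E)-4-{[tert-butyl(dimethyl)silyl]oxy}-2-methylbut-2-enoic acid
Product: 34 8-O-[(E)-4-{[tert-butyl(dimethyl)silyl]oxy}-2-methylbut-2-enoyl] derivative of 29
Conditions: DCC, DMAP (cat.), CH2Cl2, 0 °C → rt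
Reagents that add atoms: none
Why: Steglich esterification acylates the secondary C8 hydroxyl, the tertiary hemiketal hydroxyl at C1 being too hindered to compete.

Step 21
Reactants: 34 8-O-[(E)-4-{[tert-butyl(dimethyl)silyl]oxy}-2-methylbut-2-enoyl] derivative of 29
Product: 35 (1S,4R,5E,8S,10R)-13-acetoxy-1-hydroxy-8-[(E)-4-hydroxy-2-methylbut-2-enoyloxy]-1,4-epoxygermacra-5,7(11)-dien-12,6-olide (CNP0154520.1)
Conditions: HF·pyridine, pyridine, THF, 0 °C
Reagents that add atoms: none
Why: Fluoride-induced desilylation under pyridine buffering cleaves the primary allylic silyl ether without affecting the hemiketal, the acetate, the enol lactone or the enoate geometry, and gives the target.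

Compound list
1 | diethyl furan-3,4-dicarboxylate | CCOC(=O)c1cocc1C(=O)OCC | starting material
2 | furan-3,4-diyldimethanol | OCc1cocc1CO | intermediate
3 | [4-({[tert-butyl(dimethyl)silyl]oxy}methyl)furan-3-yl]methanol | OCc1cocc1CO[Si](C)(C)C(C)(C)C | intermediate
4 | 4-({[tert-butyl(dimethyl)silyl]oxy}methyl)furan-3-carbaldehyde | O=Cc1cocc1CO[Si](C)(C)C(C)(C)C | intermediate
5 | vinylmagnesium bromide | C=C[Mg]Br | starting material
6 | rac-1-[4-({[tert-butyl(dimethyl)silyl]oxy}methyl)furan-3-yl]prop-2-en-1-ol | C=CC(O)c1cocc1CO[Si](C)(C)C(C)(C)C | intermediate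
7 | (S)-1-[4-({[tert-butyl(dimethyl)silyl]oxy}methyl)furan-3-yl]prop-2-en-1-ol | C=C[C@H](O)c1cocc1CO[Si](C)(C)C(C)(C)C | intermediate
8 | 2-methylprop-2-en-1-ol | CC(=C)CO | starting material
9 | (S)-(2-methyloxiran-2-yl)methanol [(S)-2-methylglycidol] | C[C@]1(CO)CO1 | intermediate
10 | (R)-(2-methyloxiran-2-yl)methyl 4-methylbenzenesulfonate | C[C@]1(COS(=O)(=O)c2ccc(C)cc2)CO1 | intermediate
11 | 2-methylbut-1-en-3-yne | C=C(C)C#C | starting material
12 | lithium 3-methylbut-3-en-1-ynide | [Li]C#CC(C)=C | intermediate
13 | (R)-2-hydroxy-2,6-dimethylhept-6-en-4-yn-1-yl 4-methylbenzenesulfonate | C=C(C)C#CC[C@@](C)(O)COS(=O)(=O)c1ccc(C)cc1 | intermediate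
14 | (R)-2-methyl-2-(4-methylpent-4-en-2-yn-1-yl)oxirane | C[C@@]1(CC#CC(C)=C)CO1 | intermediate
15 | dilithio derivative of 7 (lithium alkoxide, lithiated at the furan carbon between the ring oxygen and the carbinol-bearing carbon) | C=C[C@H](O[Li])c1c([Li])occ1CO[Si](C)(C)C(C)(C)C | intermediate
16 | (S)-1-{4-({[tert-butyl(dimethyl)silyl]oxy}methyl)-2-[(R)-2-hydroxy-2,6-dimethylhept-6-en-4-yn-1-yl]furan-3-yl}prop-2-en-1-ol | C=C[C@H](O)c1c(C[C@](C)(O)CC#CC(C)=C)occ1CO[Si](C)(C)C(C)(C)C | intermediate
17 | (S)-1-{4-(hydroxymethyl)-2-[(R)-2-hydroxy-2,6-dimethylhept-6-en-4-yn-1-yl]furan-3-yl}prop-2-en-1-ol | C=C[C@H](O)c1c(C[C@](C)(O)CC#CC(C)=C)occ1CO | intermediate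
18 | {5-[(R)-2-hydroxy-2,6-dimethylhept-6-en-4-yn-1-yl]-4-[(S)-1-hydroxyprop-2-en-1-yl]furan-3-yl}methyl acetate | C=C[C@H](O)c1c(C[C@](C)(O)CC#CC(C)=C)occ1COC(C)=O | intermediate
19 | {4-[(S)-1-hydroxyprop-2-en-1-yl]-5-{[(R)-2-methyl-5-(prop-1-en-2-yl)-2,3-dihydrofuran-2-yl]methyl}furan-3-yl}methyl acetate | C=C[C@H](O)c1c(C[C@@]2(C)CC=C(C(C)=C)O2)occ1COC(C)=O | intermediate
20 | {5-[(R)-2-hydroxy-2,6-dimethyl-5-oxohept-6-en-1-yl]-4-[(S)-1-hydroxyprop-2-en-1-yl]furan-3-yl}methyl acetate | C=C[C@H](O)c1c(C[C@](C)(O)CCC(=O)C(C)=C)occ1COC(C)=O | intermediate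
21 | (4R,8S)-silylene-bridged furan (diisopropylsilylene acetal of the C4 and C8 hydroxyls of 20) | CC(=O)OCc1coc2c1[C@H](C=C)O[Si](C(C)C)(C(C)C)O[C@](C)(CCC(=O)C(C)=C)C2 | intermediate
22 | 2,5-endoperoxide of furan 21 (peroxide bridge between C6 and C12) | CC(=O)OCC1=C2[C@H](C=C)O[Si](C(C)C)(C(C)C)O[C@](C)(CCC(=O)C(C)=C)CC23OOC1O3 | intermediate
23 | (4R,8S)-silylene-bridged γ-hydroxybutenolide (C12 carbonyl, C6 hemiketal hydroxyl, C6 epimers) | CC(=O)OCC1=C2[C@H](C=C)O[Si](C(C)C)(C(C)C)O[C@](C)(CCC(=O)C(C)=C)CC2(O)OC1=O | intermediate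
24 | C6 methanesulfonate of 23 | CC(=O)OCC1=C2[C@H](C=C)O[Si](C(C)C)(C(C)C)O[C@](C)(CCC(=O)C(C)=C)CC2(OS(C)(=O)=O)OC1=O | intermediate
25 | (4R,5E,8S)-silylene-bridged seco diene (metathesis precursor: C1 isopropenyl ketone, C8 vinyl, 5E alkylidene butenolide, C13 acetate) | CC(=O)OCC1=C2[C@H](C=C)O[Si](C(C)C)(C(C)C)O[C@](C)(CCC(=O)C(C)=C)/C=C2/OC1=O | intermediate
26 | (4R,5E,8S,9Z)-13-acetoxy-1-oxogermacra-5,7(11),9-trien-12,6-olide O4,O8-diisopropylsilylene | CC(=O)OCC1=C2/C(=C\[C@@]3(C)CCC(=O)/C(C)=C\[C@@H]2O[Si](C(C)C)(C(C)C)O3)OC1=O | intermediate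
27 | (4R,5E,8S)-13-acetoxy-1-oxogermacra-5,7(11)-dien-12,6-olide O4,O8-diisopropylsilylene (C10 epimers) | CC(=O)OCC1=C2/C(=C\[C@@]3(C)CCC(=O)C(C)C[C@@H]2O[Si](C(C)C)(C(C)C)O3)OC1=O | intermediate
28 | (4R,5E,8S)-13-acetoxy-4,8-dihydroxy-1-oxogermacra-5,7(11)-dien-12,6-olide (C10 epimers) | CC(=O)OCC1=C2/C(=C\[C@](C)(O)CCC(=O)C(C)C[C@@H]2O)OC1=O | intermediate
29 | (1S,4R,5E,8S,10R)-13-acetoxy-1,8-dihydroxy-1,4-epoxygermacra-5,7(11)-dien-12,6-olide | CC(=O)OCC1=C2/C(=C\[C@@]3(C)CC[C@](O)(O3)[C@H](C)C[C@@H]2O)OC1=O | intermediate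
30 | 2-{[tert-butyl(dimethyl)silyl]oxy}acetaldehyde | O=CCO[Si](C)(C)C(C)(C)C | starting material
31 | ethyl 2-(triphenylphosphoranylidene)propanoate | CCOC(=O)C(C)=P(c1ccccc1)(c1ccccc1)c1ccccc1 | starting material
32 | ethyl (E)-4-{[tert-butyl(dimethyl)silyl]oxy}-2-methylbut-2-enoate | CCOC(=O)/C(C)=C/CO[Si](C)(C)C(C)(C)C | intermediate
33 | (E)-4-{[tert-butyl(dimethyl)silyl]oxy}-2-methylbut-2-enoic acid | OC(=O)/C(C)=C/CO[Si](C)(C)C(C)(C)C | intermediate
34 | 8-O-[(E)-4-{[tert-butyl(dimethyl)silyl]oxy}-2-methylbut-2-enoyl] derivative of 29 | CC(=O)OCC1=C2/C(=C\[C@@]3(C)CC[C@](O)(O3)[C@H](C)C[C@@H]2OC(=O)/C(C)=C/CO[Si](C)(C)C(C)(C)C)OC1=O | intermediate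
35 | (1S,4R,5E,8S,10R)-13-acetoxy-1-hydroxy-8-[(E)-4-hydroxy-2-methylbut-2-enoyloxy]-1,4-epoxygermacra-5,7(11)-dien-12,6-olide (CNP0154520.1) | CC(=O)OCC1=C2/C(=C\[C@@]3(C)CC[C@](O)(O3)[C@H](C)C[C@@H]2OC(=O)/C(C)=C/CO)OC1=O | target

Total step count: 21 steps.
Longest linear sequence: 17 steps (steps 1–5, 8–17, 20 and 21).

Steps most likely to fail

1. Step 15. Ring closure may lose out to intermolecular metathesis, or stall after initiation, because the ruthenium carbene at C9 has to add to an electron-poor 1,1-disubstituted alkene through a strained ten-membered transition state. The fallback sets out from 25. Luche reduction (NaBH4, CeCl3·7H2O, MeOH–THF, −78 °C) converts the C1 ketone chemoselectively into the C1 allylic alcohol seco diene F1 (both C1 epimers). Its more electron-rich isopropenyl carbinol alkene, helped by the free allylic hydroxyl, should undergo ring-closing metathesis with the same catalyst to the ten-membered allylic alcohol F2. Oxidation with Dess–Martin periodinane then comes back to the route at 26.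

2. Step 12. Intermolecular silylation to oligomeric siloxanes, or capture of the silyl triflate by the hemiketal tautomer, may outrun closure of the eight-membered ring across the hindered tertiary hydroxyl. The fallback sets out from 20 and gives up the template at this stage. Both hydroxyls are protected separately (TESOTf, 2,6-lutidine, CH2Cl2, −78 °C) to give bis(triethylsilyl) ether F3. Photo-oxygenation as in step 13 gives, through endoperoxide F4, hydroxybutenolide F5. Dehydration as in step 14 gives, through mesylate F6, the alkylidene butenolide as the isomer expected for an open chain, the (5Z)-alkylidene butenolide F7 (C4 cis to the ring oxygen). Irradiation (350 nm, benzene) interconverts the two alkene isomers photochemically; the (5E)-alkylidene butenolide F8 is separated and the Z isomer is returned to the irradiation. HF·pyridine then frees (5E)-diol F9, in which O4 and O8 are held close across the alkene, so that bridging with iPr2Si(OTf)2 and 2,6-lutidine should be easy and comes back to the route at 25.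

3. Step 17. Epimerisation at C10 may be slow, or the equilibrium may not favour the required epimer strongly enough, so that a mixture persists. The fallback sets out from 26 and leaves out step 16. HF·pyridine removes the bridge to give enone diol F10, which should close across the ring to allylic hemiketal F11 with the C9–C10 alkene still in place. Steglich esterification with 33, as in step 20, caps the C8 hydroxyl and gives ester F12. Hydrogenation with [Ir(cod)(PCy3)(py)]PF6 under H2 in CH2Cl2, directed by the tertiary C1 hydroxyl, should add hydrogen to the alkene face syn to that hydroxyl; this places the C10 hydrogen cis to the C1 hydroxyl, as in the target, and comes back to the route at 34.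

Further compounds
F1 | step 15 | (4R,5E,8S)-silylene-bridged seco diene with C1 allylic alcohol (C1 epimers) | CC(=O)OCC1=C2[C@H](C=C)O[Si](C(C)C)(C(C)C)O[C@](C)(CCC(O)C(C)=C)/C=C2/OC1=O
F2 | step 15 | (4R,5E,8S,9Z)-ten-membered C1 allylic alcohol, O4,O8-diisopropylsilylene (C1 epimers) | CC(=O)OCC1=C2/C(=C\[C@@]3(C)CCC(O)/C(C)=C\[C@@H]2O[Si](C(C)C)(C(C)C)O3)OC1=O
F3 | step 12 | bis(triethylsilyl) ether of 20 | CC[Si](CC)(CC)O[C@@H](C=C)c1c(C[C@](C)(O[Si](CC)(CC)CC)CCC(=O)C(C)=C)occ1COC(C)=O
F4 | step 12 | 2,5-endoperoxide of furan F3 | CC(=O)OCC1=C([C@H](C=C)O[Si](CC)(CC)CC)C2(C[C@](C)(O[Si](CC)(CC)CC)CCC(=O)C(C)=C)OOC1O2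
F5 | step 12 | bis(triethylsilyl) γ-hydroxybutenolide (C6 epimers) | CC(=O)OCC1=C([C@H](C=C)O[Si](CC)(CC)CC)C(O)(C[C@](C)(O[Si](CC)(CC)CC)CCC(=O)C(C)=C)OC1=O
F6 | step 12 | C6 methanesulfonate of F5 | CC(=O)OCC1=C([C@H](C=C)O[Si](CC)(CC)CC)C(OS(C)(=O)=O)(C[C@](C)(O[Si](CC)(CC)CC)CCC(=O)C(C)=C)OC1=O
F7 | step 12 | (4R,5Z,8S)-bis(triethylsilyl) alkylidene butenolide | CC(=O)OCC1=C([C@H](C=C)O[Si](CC)(CC)CC)/C(=C/[C@](C)(O[Si](CC)(CC)CC)CCC(=O)C(C)=C)OC1=O
F8 | step 12 | (4R,5E,8S)-bis(triethylsilyl) alkylidene butenolide | CC(=O)OCC1=C([C@H](C=C)O[Si](CC)(CC)CC)/C(=C\[C@](C)(O[Si](CC)(CC)CC)CCC(=O)C(C)=C)OC1=O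
F9 | step 12 | (4R,5E,8S)-4,8-dihydroxy seco diene | CC(=O)OCC1=C([C@H](C=C)O)/C(=C\[C@](C)(O)CCC(=O)C(C)=C)OC1=O
F10 | step 17 | (4R,5E,8S,9Z)-13-acetoxy-4,8-dihydroxy-1-oxogermacra-5,7(11),9-trien-12,6-olide | CC(=O)OCC1=C2/C(=C\[C@](C)(O)CCC(=O)/C(C)=C\[C@@H]2O)OC1=O
F11 | step 17 | (1S,4R,5E,8S,9Z)-13-acetoxy-1,8-dihydroxy-1,4-epoxygermacra-5,7(11),9-trien-12,6-olide | CC(=O)OCC1=C2/C(=C\[C@@]3(C)CC[C@](O)(O3)/C(C)=C\[C@@H]2O)OC1=O
F12 | step 17 | 8-O-[(E)-4-{[tert-butyl(dimethyl)silyl]oxy}-2-methylbut-2-enoyl] derivative of F11 | CC(=O)OCC1=C2/C(=C\[C@@]3(C)CC[C@](O)(O3)/C(C)=C\[C@@H]2OC(=O)/C(C)=C/CO[Si](C)(C)C(C)(C)C)OC1=O
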